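In a one-step world Z falls at a steady pace set by the Q on offer. That pace is the natural log of Z charged over Z remaining, divided by the time, and it is the pseudo-first-order constant of that picture. I have to decide the next charge: leave it, improve transfer (ash), or add Q (cedar).

common to all: Z 16 mM
- red: Q 7.6 mM; run made earlier
- ochre: Q 30 mM; run made earlier
- flask: Q 15.2 mM; time 6.0 min; volume of the second phase over the first 0.50

| run | time / min | G / % |
|---|---|---|
| red | 0.500 | 0.3 |
| red | 1.50 | 3.5 |
| red | 3.00 | 6.8 |
| red | 4.00 | 7.2 |
| red | 6.00 | 13.1 |
| ochre | 0.500 | 0.2 |
| ochre | 1.50 | 7.5 |
| ochre | 3.00 | 19.3 |
| ochre | 4.00 | 26.6 |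
| ochre | 6.00 | 37.4 |

(readings scatter by 1 percentage point)

- amount of G at 6.0 min, in percent of the Z charged
- the change that raises the amount of G at 6.0 min, in percent of the Z charged most ("none" if none brings more than 2 percentage points) (ash / cedar / none)
- amount of G at 6.0 min, in percent of the Z charged, after ash

- in the second phase: Q; everything else is in the first
- charges count per volume of the first phase; a concentration in a rate is the amount of a species over the volume of its own phase; every rate counts per litre of the first phase
- the earlier runs hold the two phases in the same ratio of volumes as the flask asked about

Both runs charge the same Z and are read at 6.00 min, so I divide one pace by the other and time drops out. The red run gives 0.0234 /min and the ochre run 0.0781 /min. Set against the ratio of Q charges, that is an order in Q of 0.877. Scaled from the red run, the pace at the flask's charge is 0.0430 /min; I call this the charge-scaled pace. It gives me 22.7% of G at 6.0 min, and cedar gives 37.7%, a gain of 15 percentage points.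

Both runs read near zero at 0.500 min, which I read as a lag. If ash took that whole time away, my pace would be multiplied by 1.09. That factor is less than the 1.84 from cedar, and it gives ash about 24.5%. Neither run changes transfer, so past the lag I have no reading of ash. I charge more Q.

The forecast says 22%, cedar and 26%, calling the runs “close to first order in Q”. Its 22% stands beside my 22.7%.

The flask gives 21.3%, and 27.2% after ash; cedar adds 17 points and ash 5.9 points, so cedar stands. At 6.00 min the flask holds Q at 49.3% of its own charge. Its pace read back from the result is 0.0399 /min, below the charge-scaled 0.0430 /min.

    E ⇌ Q, rate k1*([E] - [Q]/K1) per volume of the first phase (partition coefficient = 3.07, kL = 0.00428 /s)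
    Z + E ⇌ G (K = 455 /M, k = 0.412 /M/s)
    E ⇌ D (K = 1.30, k = 0.00498 /s)
    2 E → J (k = 0.0748 /M/s)

On the same charges read at 15 min, the charge-scaled pace gives 47.5% of G. The simulated neighbour flask holds 37.7%, less, with Q at 26.9% of its own charge.

Readings and results stem from a simulated flask for an exercise, noise included.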